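**Plan**

1. Retrosynthesis: the two silyl ethers (C15–O, C8–O) are removed; C9–H is traced back to C9–B (boron is a temporary carrier on C9); the C9–C11 bond is cut while C8–O is re‑closed onto C9. This gives a ring‑B C8–C9 oxirane bearing Bpin on C9, plus the intact C6 side chain as a primary organolithium. The decalin is then cut at C9–C10 and C4–C5 (Br+‑initiated polyene cyclization) back to (E)‑geranylacetone.
2. Enabling feature: in ring B the C8 tertiary carbinol and the C9 methine are vicinal, with C8–O and C9–C11 trans (O on the α face, C11 on the β face beside the axial C10 methyl). This is the pattern of an anti opening of a C8–C9 epoxide at C9 by carbon. C9 keeps a hydrogen in the target, so it can carry boron for a while, and C11 is delivered from inside (1,2‑shift from B to C9) to a face that no external nucleophile can reach.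
3. Forward order: chain first (geranylacetone → 1,1‑diboryl triene); rings A and B together in one cationic cascade that ends as the C8=C9 alkenyl boronate; then epoxide, fragment union, B→H and desilylation. The side chain is made separately by carboalumination.
4. Stereochemistry: C3 from the chiral Lewis‑base catalyst of the bromocyclization; C5/C10 from the chair–chair cascade of the E‑olefin; C8 from epoxidation anti to the C10 methyl; C9 from the anti 1,2‑shift and then from H‑atom delivery to the C9 radical on the open α face; C13=C14 (E) from syn‑carboalumination.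

Key step: step 8

Remark: labdane numbering is used for ring atoms (C3 = CHBr, C4 = CMe2, C8 = carbinol carbon, C9 = methine bearing the side chain, C10 = angular carbon, C11 = first side‑chain carbon); "β" means the decalin face carrying the C10 methyl, "α" the other face; absolute configurations are those of the SMILES (target 3R,5S,8S,9S,10R).
Remark: tris(pinacolboryl)methane 2 is taken as a purchasable reagent, and the antipode of the chiral bromocyclization catalyst is chosen that delivers the (3R)‑bromide.

Step 1
Reactants: 1 (E)-geranylacetone [(5E)-6,10-dimethylundeca-5,9-dien-2-one]; 2 tris(pinacolboryl)methane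
Product: 4 (5E)-1,1-bis(pinacolboryl)-2,6,10-trimethylundeca-1,5,9-triene, via lithium tris(pinacolboryl)methanide 3 (not isolated)
Conditions: 2, LiTMP, THF, 0 °C; then 1, 0 °C → rt
Reagents that add atoms: none
Why: Boron–Wittig condensation, in which the triboryl‑stabilised carbanion adds to the methyl ketone and the β‑oxido borane loses pinB–O− by B–O elimination; the two boryl groups on the new olefin carbon (future C9) are identical, so no olefin geometry has to be controlled.

Step 2
Reactants: 4 (5E)-1,1-bis(pinacolboryl)-2,6,10-trimethylundeca-1,5,9-triene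
Product: 5 ring-B alkenyl boronate 2-[(4aS,6R,8aR)-6-bromo-2,5,5,8a-tetramethyl-3,4,4a,5,6,7,8,8a-octahydronaphthalen-1-yl]-4,4,5,5-tetramethyl-1,3,2-dioxaborolane (3β-Br equatorial; trans-decalin; C8=C9 olefin; Bpin on C9)
Conditions: DBDMH (1.0 equiv), chiral BINOL-derived thiophosphoramide (10 mol %), toluene/CH2Cl2, −78 °C
Reagents that add atoms: 1,3-dibromo-5,5-dimethylhydantoin (DBDMH), CC1(C)N(Br)C(=O)N(Br)C1=O
Why: Proposed new method: catalyst‑bound Br+ should open the most electron‑rich (terminal) olefin enantioselectively (sets C3), and the chair–chair cascade of the E‑olefin (sets C5 and C10, trans‑decalin, equatorial Br) should end when the boron‑bearing carbon attacks the C10 cation, because the C8 cation so formed is flanked by two C–B bonds of which one is always axial and is lost to the hydantoin anion, leaving the C8=C9 alkenyl boronate as the only possible olefin isomer; the closest known reaction types are vinylsilane‑terminated cation–olefin cyclization, ipso‑substitution of alkenylboronates by carbocations, and Lewis‑base‑catalysed enantioselective bromocyclization of polyenes.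

Step 3
Reactants: 5 ring-B alkenyl boronate
Product: 6 oxiranyl boronate (8α,9α-epoxide of 5; Bpin on C9; methyl on C8; oxygen on the face opposite the C10 methyl)
Conditions: DMDO, acetone, −20 → 0 °C
Reagents that add atoms: dimethyldioxirane (DMDO), CC1(C)OO1
Why: Neutral dioxirane epoxidation of an alkenyl pinacol boronate (known reaction type) should take place on the α face, anti to the axial C10 methyl, which fixes the C8–O configuration of the target.

Step 4
Reactants: 7 tert-butyl(but-3-yn-1-yloxy)dimethylsilane
Product: 9 (2E)-5-(tert-butyldimethylsilyloxy)-3-methylpent-2-en-1-ol, via alkenyldimethylalane 8 (not isolated)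
Conditions: Me3Al, Cp2ZrCl2 (cat.), CH2Cl2, 0 °C → rt; then n-BuLi, THF, −78 °C; (CH2O)n, rt
Reagents that add atoms: trimethylaluminium, C[Al](C)C; paraformaldehyde (as formaldehyde), C=O
Why: Negishi carboalumination adds Me and Al syn across the terminal alkyne, and the alkenylalane, activated by n‑BuLi, is hydroxymethylated with retention, so the trisubstituted olefin should form as the E isomer only.

Step 5
Reactants: 9 (2E)-5-(tert-butyldimethylsilyloxy)-3-methylpent-2-en-1-ol
Product: 10 (2E)-1-(tert-butyldiphenylsilyloxy)-5-(tert-butyldimethylsilyloxy)-3-methylpent-2-ene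
Conditions: TBDPSCl, imidazole, DMF, rt
Reagents that add atoms: tert-butylchlorodiphenylsilane (TBDPSCl), CC(C)(C)[Si](Cl)(c1ccccc1)c1ccccc1
Why: Standard silylation of the primary allylic alcohol with a group that survives the mild acid of step 6 and the organolithium chemistry of steps 8 and 9.

Step 6
Reactants: 10 (2E)-1-(tert-butyldiphenylsilyloxy)-5-(tert-butyldimethylsilyloxy)-3-methylpent-2-ene
Product: 11 (3E)-5-(tert-butyldiphenylsilyloxy)-3-methylpent-3-en-1-ol
Conditions: PPTS (cat.), EtOH, 40 °C
Reagents that add atoms: none
Why: A primary TBS ether is solvolysed by mild acid much faster than a TBDPS ether, so the homoallylic alcohol should be released selectively.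

Step 7
Reactants: 11 (3E)-5-(tert-butyldiphenylsilyloxy)-3-methylpent-3-en-1-ol
Product: 12 tert-butyl{[(2E)-5-iodo-3-methylpent-2-en-1-yl]oxy}diphenylsilane
Conditions: I2, PPh3, imidazole, CH2Cl2, 0 °C
Reagents that add atoms: iodine, II
Why: Appel‑type iodination converts the primary alcohol into the iodide by SN2 at an unhindered carbon without touching the olefin or the allylic silyl ether.

Step 8
Reactants: 12 tert-butyl{[(2E)-5-iodo-3-methylpent-2-en-1-yl]oxy}diphenylsilane; 6 oxiranyl boronate
Product: 15 tertiary boronate (3β-Br; side chain on C9 β; Bpin on C9 α; 8α-OSiEt3; 8β-methyl; 15-OTBDPS; 13E), via homoallylic organolithium 13 (not isolated), via oxiranyl borate complex 14 (not isolated)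
Conditions: 12, t-BuLi (2 equiv), Et2O/pentane, −78 °C; then 6, THF, −78 °C; then TESOTf, −78 °C → rt
Reagents that add atoms: triethylsilyl trifluoromethanesulfonate (TESOTf), CC[Si](CC)(CC)OS(=O)(=O)C(F)(F)F
Why: Proposed new method: iodine–lithium exchange gives the primary organolithium 13, which adds to the Lewis‑acidic boron of 6 to give the four‑coordinate oxiranyl borate 14; O‑silylation of the epoxide by TESOTf then triggers a strain‑releasing 1,2‑metallate shift in which C11 moves from boron to C9 as the C9–O bond breaks, so the C9–C11 bond, the C8 tertiary silyl ether and a C9 tertiary boronate arise in one event. The closest known reaction type is the homologation of boronic esters with lithiated epoxides (silyl‑triflate‑promoted ring‑opening 1,2‑metallate rearrangement of oxiranyl borates), here entered from the opposite side (oxiranyl boronate plus organolithium) and on a fully substituted, ring‑fused epoxide. No ring is closed; the temporary oxirane is opened and the decalin is untouched. C9 is controlled by the stereospecific anti course of the shift (C11 enters anti to the departing α oxygen, that is, on the β face next to the axial C10 methyl), and C8 keeps the α C–O bond set in step 3. The step needs C9–O cleavage with alkyl migration instead of C8–O ionisation or pinacol‑oxygen migration; the borate on C9 secures this because only C9 bears a migrating group and the B–C11 bond can lie antiperiplanar to C9–O, while −78 °C keeps the organolithium away from the equatorial neopentyl C–Br bond.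

Step 9
Reactants: 15 tertiary boronate
Product: 17 bis-silyl ether of the target (8-O-SiEt3; 15-O-TBDPS; 9α-H), via lithium phenylborate 16 (not isolated)
Conditions: PhLi, THF, −78 → 0 °C; then Mn(OAc)3·2H2O, 4-tert-butylcatechol, rt
Reagents that add atoms: none
Why: Radical protodeboronation of an alkyl pinacol boronate: one‑electron oxidation of aryl borate 16 by Mn(III) releases the tertiary C9 radical, and the catechol should deliver hydrogen to the α face because the β face is blocked by the axial C10 and C8 methyl groups, which gives 9α‑H with the side chain β whatever the C9 configuration of 15.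

Step 10
Reactants: 17 bis-silyl ether of the target
Product: 18 (2E)-5-[(1S,2S,4aS,6R,8aR)-6-bromo-2-hydroxy-2,5,5,8a-tetramethyldecahydronaphthalen-1-yl]-3-methylpent-2-en-1-ol (target)
Conditions: TBAF, THF, rt → 40 °C
Reagents that add atoms: none
Why: Fluoride cleaves the primary TBDPS and the tertiary TES ether, and the equatorial secondary bromide, which has no antiperiplanar hydrogen, should survive.

**Compound list**

1 | (E)-geranylacetone [(5E)-6,10-dimethylundeca-5,9-dien-2-one] | CC(=O)CC/C=C(\C)CCC=C(C)C | starting material
2 | tris(pinacolboryl)methane | CC1(C)OB(OC1(C)C)C(B1OC(C)(C)C(C)(C)O1)B1OC(C)(C)C(C)(C)O1 | starting material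
3 | lithium tris(pinacolboryl)methanide | [Li]C(B1OC(C)(C)C(C)(C)O1)(B1OC(C)(C)C(C)(C)O1)B1OC(C)(C)C(C)(C)O1 | intermediate
4 | (5E)-1,1-bis(pinacolboryl)-2,6,10-trimethylundeca-1,5,9-triene | CC(=C(B1OC(C)(C)C(C)(C)O1)B1OC(C)(C)C(C)(C)O1)CC/C=C(\C)CCC=C(C)C | intermediate
5 | ring-B alkenyl boronate (3β-bromo, C8=C9, Bpin on C9, trans-decalin; 4aS,6R,8aR) | C1(B3OC(C)(C)C(C)(C)O3)[C@]2(C)CC[C@@H](Br)C(C)(C)[C@H]2CCC=1C | intermediate
6 | oxiranyl boronate (8α,9α-epoxide of 5) | O1[C@]2(B3OC(C)(C)C(C)(C)O3)[C@]4(C)CC[C@@H](Br)C(C)(C)[C@H]4CC[C@]12C | intermediate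
7 | tert-butyl(but-3-yn-1-yloxy)dimethylsilane | C#CCCO[Si](C)(C)C(C)(C)C | starting material
8 | (E)-[4-(tert-butyldimethylsilyloxy)-2-methylbut-1-en-1-yl]dimethylalane | C[Al](C)/C=C(\C)CCO[Si](C)(C)C(C)(C)C | intermediate
9 | (2E)-5-(tert-butyldimethylsilyloxy)-3-methylpent-2-en-1-ol | OC/C=C(\C)CCO[Si](C)(C)C(C)(C)C | intermediate
10 | (2E)-1-(tert-butyldiphenylsilyloxy)-5-(tert-butyldimethylsilyloxy)-3-methylpent-2-ene | CC(C)(C)[Si](c1ccccc1)(c1ccccc1)OC/C=C(\C)CCO[Si](C)(C)C(C)(C)C | intermediate
11 | (3E)-5-(tert-butyldiphenylsilyloxy)-3-methylpent-3-en-1-ol | CC(C)(C)[Si](c1ccccc1)(c1ccccc1)OC/C=C(\C)CCO | intermediate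
12 | tert-butyl{[(2E)-5-iodo-3-methylpent-2-en-1-yl]oxy}diphenylsilane | CC(C)(C)[Si](c1ccccc1)(c1ccccc1)OC/C=C(\C)CCI | intermediate
13 | [(3E)-5-(tert-butyldiphenylsilyloxy)-3-methylpent-3-en-1-yl]lithium | CC(C)(C)[Si](c1ccccc1)(c1ccccc1)OC/C=C(\C)CC[Li] | intermediate
14 | lithium oxiranyl borate (13 added to boron of 6) | [Li+].O1[C@]2([B-]3(CC/C(C)=C/CO[Si](c5ccccc5)(c5ccccc5)C(C)(C)C)OC(C)(C)C(C)(C)O3)[C@]4(C)CC[C@@H](Br)C(C)(C)[C@H]4CC[C@]12C | intermediate
15 | tertiary boronate (C9: side chain β, Bpin α; 8α-OSiEt3; 15-OTBDPS) | C/C(=C\CO[Si](c1ccccc1)(c1ccccc1)C(C)(C)C)CC[C@@]1(B3OC(C)(C)C(C)(C)O3)[C@]2(C)CC[C@@H](Br)C(C)(C)[C@H]2CC[C@]1(C)O[Si](CC)(CC)CC | intermediate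
16 | lithium phenylborate of 15 | [Li+].C/C(=C\CO[Si](c1ccccc1)(c1ccccc1)C(C)(C)C)CC[C@@]1([B-]3(c4ccccc4)OC(C)(C)C(C)(C)O3)[C@]2(C)CC[C@@H](Br)C(C)(C)[C@H]2CC[C@]1(C)O[Si](CC)(CC)CC | intermediate
17 | bis-silyl ether of the target (8-O-SiEt3, 15-O-TBDPS) | C/C(=C\CO[Si](c1ccccc1)(c1ccccc1)C(C)(C)C)CC[C@H]1[C@]2(C)CC[C@@H](Br)C(C)(C)[C@H]2CC[C@]1(C)O[Si](CC)(CC)CC | intermediate
18 | (2E)-5-[(1S,2S,4aS,6R,8aR)-6-bromo-2-hydroxy-2,5,5,8a-tetramethyldecahydronaphthalen-1-yl]-3-methylpent-2-en-1-ol | C/C(=C\CO)CC[C@H]1[C@]2(C)CC[C@@H](Br)C(C)(C)[C@H]2CC[C@]1(C)O | target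

**Step count and risks**

Total steps: 10. Longest linear sequence: 7 steps (steps 4–10, from 7); the ring branch from 1 is 6 steps (1, 2, 3, 8, 9, 10).

Steps most likely to fail:

Step 2 (Proposed new method). The congested diboryl carbon may be too slow to capture the C10 cation, so the cascade may stop by proton loss after the first ring; the bicyclic cation may also lose a proton instead of a boryl group. The fallback uses known chemistry, sets out from 1 and returns at 5. Peterson olefination of 1 with bis(trimethylsilyl)methyllithium gives the vinylsilane, of which the (Z)-isomer F1 (silicon cis to the chain, hence axial on C9 in the chair) is used. The same catalytic bromocyclization then ends by the classical ipso‑desilylation of a vinylsilane terminator and gives the Δ8 olefin F2 (C9–H). Hydroboration–oxidation (BH3·THF; NaOH, H2O2) from the α face gives the 9α-ol F3. Dess–Martin oxidation gives the 9-ketone F4. KHMDS/PhNTf2 gives the enol triflate F5 (only C8 bears an α‑hydrogen). Miyaura borylation (B2pin2, PdCl2(PPh3)2, PPh3, KOPh) returns 5.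

Step 8 (Proposed new method). After O‑silylation the oxirane may ionise at C8 and eject the boron group (deborylative fragmentation) instead of undergoing the 1,2‑shift, or the borate may not form at the congested boron. The fallback uses known chemistry, sets out from 5 and returns at 18. 2-(2-Lithioethyl)-2-methyl-1,3-dioxolane F6 (from the commercial bromide and t-BuLi) is added to 5, and the alkenyl borate is treated with I2 and then NaOMe (Zweifel olefination). This forms the same C9–C11 bond and gives the tetrasubstituted Δ8 olefin F7. F7 has no other olefin, so BH3·THF followed by NaOH/H2O2 should add H and OH syn from the α face (boron on the less hindered C8) to give the 8α-ol F8 with 9α‑H. Aqueous acid frees the methyl ketone F9. A Horner–Wadsworth–Emmons reaction with triethyl phosphonoacetate gives the (E)-enoate F10 after separation from the minor Z isomer, and DIBAL‑H reduction gives 18.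

Step 9. The congested tertiary boron may not accept the aryllithium, or the borate may collapse by elimination of the β‑silyloxy group to the Δ8 olefin before it is oxidised. The fallback sets out from 15 and returns at 17. KHF2 in aqueous methanol converts the pinacol boronate into the potassium trifluoroborate F11, which needs no carbon nucleophile at boron. Single‑electron oxidation under photoredox conditions (acridinium photocatalyst, blue light) with a bulky thiol as hydrogen‑atom donor then gives 17 through the same C9 radical.

**Further compounds**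

F1 | step 2 | (1Z,5E)-trimethyl(2,6,10-trimethylundeca-1,5,9-trien-1-yl)silane | C[Si](C)(C)/C=C(/C)CC/C=C(\C)CCC=C(C)C
F2 | step 2 | Δ8 olefin (3β-bromo, C8=C9, C9–H, trans-decalin) | C1[C@]2(C)CC[C@@H](Br)C(C)(C)[C@H]2CCC=1C
F3 | step 2 | 9α-ol (8β-methyl, 8α-H) | O[C@@H]1[C@]2(C)CC[C@@H](Br)C(C)(C)[C@H]2CC[C@H]1C
F4 | step 2 | 9-ketone (8β-methyl) | O=C1[C@]2(C)CC[C@@H](Br)C(C)(C)[C@H]2CC[C@H]1C
F5 | step 2 | C9 enol triflate (C8=C9) | C1(OS(=O)(=O)C(F)(F)F)[C@]2(C)CC[C@@H](Br)C(C)(C)[C@H]2CCC=1C
F6 | step 8 | 2-(2-lithioethyl)-2-methyl-1,3-dioxolane | [Li]CCC1(C)OCCO1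
F7 | step 8 | Δ8 olefin bearing the 2-(2-methyl-1,3-dioxolan-2-yl)ethyl chain on C9 | C1(CCC5(C)OCCO5)[C@]2(C)CC[C@@H](Br)C(C)(C)[C@H]2CCC=1C
F8 | step 8 | 8α-ol with 9α-H and the dioxolane side chain | CC5(OCCO5)CC[C@H]1[C@]2(C)CC[C@@H](Br)C(C)(C)[C@H]2CC[C@]1(C)O
F9 | step 8 | 8α-hydroxy methyl ketone (4-(decalinyl)butan-2-one) | CC(=O)CC[C@H]1[C@]2(C)CC[C@@H](Br)C(C)(C)[C@H]2CC[C@]1(C)O
F10 | step 8 | ethyl (2E)-enoate of the target skeleton | CCOC(=O)/C=C(\C)CC[C@H]1[C@]2(C)CC[C@@H](Br)C(C)(C)[C@H]2CC[C@]1(C)O
F11 | step 9 | potassium trifluoroborate corresponding to 15 | [K+].C/C(=C\CO[Si](c1ccccc1)(c1ccccc1)C(C)(C)C)CC[C@@]1([B-](F)(F)F)[C@]2(C)CC[C@@H](Br)C(C)(C)[C@H]2CC[C@]1(C)O[Si](CC)(CC)CC
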